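## Retrosynthetic overview

1. Target ⇒ Si–O cleavage, CBS reduction of C10=O and O-angeloylation at C8 ⇒ aldol disconnection C8–C9: ring-bound 2-substituted acrolein 16 + 3-methylbut-3-en-2-one 17.
2. Acrolein 16 ⇒ allylic oxidation (HOCl ene chlorination, N-oxide oxidation) of the isopropenyl group of a fully oxygenated carvone core 14.
3. C1–OAng ⇒ α-acyloxylation of the C2-ketone enol silane; C4–OAng/C5–OH ⇒ key C–O bond: invertive 1,2-angelate shift through an acyloxonium ion from the C5-angelate/C4α-alcohol 9.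
4. C2=O/C3–OH ⇒ OH-directed epoxidation and DMSO oxidation of the carvone C=C; C4α-OH ⇒ Luche reduction; C5–O ⇒ Rubottom oxidation of (R)-carvone (carvone C1/C2/C3/C4/C5/C6 = target C4/C3/C2/C1/C6/C5).
5. Rings: the only ring is carried intact from (R)-carvone; no ring-forming step.

Assumption and convention (one line): the target is taken as drawn, (1R,3R,4S,5S,6S,8S,10R) in bisabolane numbering; ring atoms carry the target's numbers throughout (C2 = ring C=O, C3 = C–CH3, C6 = carbon bearing the side chain C7–C14); β = face of O1, O4, O5 and 3-CH3 in the target, α = face of the C6 substituent and 3-OH; Ang = angeloyl = (Z)-2-methylbut-2-enoyl; compounds 1, 5 and 17 are bought.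

## Route

Step 1
Reactants: 1 (R)-(−)-carvone
Product: 4 trans-6-hydroxycarvone (new OH = 5β-OH of the target), via TMS dienol ether 2 (not isolated), via 6-silyloxycarvone 3 (not isolated)
Conditions: LDA, THF, −78 °C; TMSCl; then mCPBA, hexane–CH2Cl2, −15 °C; 1 M HCl, THF, 0 °C
Reagents that add atoms: mCPBA O=C(OO)c1cccc(Cl)c1; chlorotrimethylsilane C[Si](C)(C)Cl (silicon stays only in 2 and 3)
Why: Rubottom oxidation: kinetic α′-enolisation, then the peracid epoxidises the electron-rich enol silane (not the isopropenyl or enone C=C) anti to the adjacent isopropenyl group, so the new C–O bond is trans to it (C5 β).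

Step 2
Reactants: 4 trans-6-hydroxycarvone; 5 angelic acid
Product: 6 trans-6-angeloyloxycarvone (5β-OAng)
Conditions: 5, 2,4,6-Cl3C6H2COCl, Et3N, PhMe, 23 °C, filter; then 4, PhMe, 70 °C (no DMAP)
Reagents that add atoms: none
Why: Yamaguchi-type mixed-anhydride esterification without a nucleophilic catalyst, so the angelate cannot isomerise Z→E by conjugate addition; the enolisable carbinol carbon can only settle in the trans (β) configuration already present.

Step 3
Reactants: 6 trans-6-angeloyloxycarvone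
Product: 7 allylic alcohol (5β-OAng; 4α-OH; Δ2)
Conditions: NaBH4, CeCl3·7H2O, MeOH, −78 °C
Reagents that add atoms: none
Why: Luche 1,2-reduction: axial hydride delivery to the half-chair with equatorial isopropenyl and OAng groups gives the pseudo-equatorial 4α-alcohol (cis to isopropenyl as in carvone → cis-carveol, trans to 5β-OAng); esters are untouched.

Step 4
Reactants: 7 allylic alcohol
Product: 8 epoxy alcohol (5β-OAng; 4α-OH; 2α,3α-epoxide)
Conditions: VO(acac)2 (3 mol%), t-BuOOH, PhMe, 0→23 °C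
Reagents that add atoms: tert-butyl hydroperoxide CC(C)(C)OO
Why: Vanadium-catalysed hydroxyl-directed (Sharpless-type) epoxidation: only the allylic-alcohol alkene reacts (isopropenyl and angelate C=C are spared) and oxygen is delivered syn to 4α-OH, which sets the C3–O bond α.

Step 5
Reactants: 8 epoxy alcohol
Product: 9 ketol (5β-OAng; 4α-OH; 3α-OH; 2-oxo)
Conditions: DMSO, BF3·OEt2 (0.3 equiv), 4 Å MS, 60 °C
Reagents that add atoms: dimethyl sulfoxide CS(C)=O
Why: DMSO oxidation of an epoxide (Kornblum-type): DMSO opens the activated epoxide at secondary C2 in the trans-diaxial (Fürst–Plattner) sense, the alkoxysulfonium collapses to the C2 ketone, and the C3–O bond is never broken, so 3α-OH/3β-CH3 is retained.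

Step 6
Reactants: 9 ketol
Product: 12 transposed ketol (4β-OAng; 3α-OH; 5β-OH; 2-oxo), via 4α-triflate 10 (not isolated), via dioxolanylium triflate 11 (not isolated)
Conditions: Tf2O, 2,6-lutidine, CH2Cl2, −40 °C; then (CF3)2CHOH–H2O 10:1, −40→23 °C
Reagents that add atoms: water O; triflic anhydride O=S(=O)(OS(=O)(=O)C(F)(F)F)C(F)(F)F (its atoms stay only in 10 and 11)
Why: Proposed new method: triflation of the neopentyl-type 4α-OH, then anchimeric displacement by the carbonyl oxygen of the trans-vicinal 5β-angelate (antiperiplanar in the ring-flipped/twist conformer) forms the C4–O bond with inversion via a cis-fused 2-alkenyl-1,3-dioxolan-2-ylium ion, which water opens under stereoelectronic control (axial ester, equatorial OH; King–Allbutt rule) to give the 4β-angelate and free 5β-OH; C3 is quaternary and carbonyl-flanked, so E1cB, epoxide formation and semipinacol shift are disfavoured, and the charge sits on the two oxygens so the Z-alkene should survive; the closest known reaction type is Winstein neighbouring-acyloxy participation (trans-2-acetoxycyclohexyl sulfonates → cis-hydroxy acetates in wet solvent, and ester-assisted inversions of carbohydrate triflates), not yet shown for an α,β-unsaturated (Z) ester or next to a tertiary α-ketol.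

Step 7
Reactants: 12 transposed ketol; 5 angelic acid
Product: 14 bis-angelate (1β,4β-di-OAng; 3α,5β-di-OTES; 2-oxo; 6α-isopropenyl), via tris-TES enol ether 13 (not isolated)
Conditions: TESOTf (3.5 equiv), Et3N, CH2Cl2, −78→0 °C, pentane filtration; then PhI(OAng)2 [premade from PhI(OAc)2 + 5, PhCl, 40 °C, vacuum], BF3·OEt2 (cat.), CH2Cl2, −78→−20 °C
Reagents that add atoms: triethylsilyl trifluoromethanesulfonate CC[Si](CC)(CC)OS(=O)(=O)C(F)(F)F
Why: One-pot silylation and Moriarty-type hypervalent-iodine α-acyloxylation of an enol silane (carboxylate ligands exchanged on iodine beforehand): TESOTf caps both hydroxyls and forms the only possible enol ether (C3 is quaternary), and angelate is delivered to C1 anti to the C6 substituent, giving the 1,6-trans (1β, equatorial) ester, which is also the thermodynamic epimer of this enolisable centre.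

Step 8
Reactants: 14 bis-angelate
Product: 15 allylic chloride (6α-(3-chloroprop-1-en-2-yl))
Conditions: Ca(OCl)2, CO2 (s), CH2Cl2–H2O, 0 °C
Reagents that add atoms: calcium hypochlorite [Ca+2].[O-]Cl.[O-]Cl
Why: Ene-type allylic chlorination with HOCl (the transformation known on carvone itself): only the electron-rich 1,1-disubstituted alkene reacts, Cl adds to the CH2 terminus and the double bond moves to the former methyl group; no stereocentre is touched.

Step 9
Reactants: 15 allylic chloride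
Product: 16 enal (6α-(3-oxoprop-1-en-2-yl))
Conditions: NMO, KI (cat.), 4 Å MS, MeCN, 23 °C
Reagents that add atoms: N-methylmorpholine N-oxide C[N+]1([O-])CCOCC1
Why: Amine N-oxide (Ganem/Kornblum-type) oxidation of an allylic halide: O-alkylation of the N-oxide and elimination give the 2-substituted acrolein under near-neutral conditions.

Step 10
Reactants: 16 enal; 17 3-methylbut-3-en-2-one
Product: 20 aldol (8S)-β-hydroxy enone, via enol borinate 18 (not isolated), via boron aldolate 19 (not isolated)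
Conditions: 17, (+)-Ipc2BCl, Et3N, Et2O, −78→0 °C; then 16, −78→−20 °C; H2O2, pH 7 buffer, MeOH, 0 °C
Reagents that add atoms: (+)-B-chlorodiisopinocampheylborane ClB([C@H]1C[C@H]2C[C@@H]([C@@H]1C)C2(C)C)[C@H]1C[C@H]2C[C@@H]([C@@H]1C)C2(C)C (its atoms stay only in 18 and 19)
Why: Paterson boron aldol of a methyl ketone: the diisopinocampheyl enol borinate adds only to the aldehyde (not the hindered ring ketone) and, under reagent control, to its Si face, which sets C8 as S (as recalled for this reagent; the antipodal reagent is used if the sense is reversed), and the minor 8-epimer is a separable diastereomer.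

Step 11
Reactants: 20 aldol (8S)-β-hydroxy enone; 5 angelic acid
Product: 21 tris-angelate enone
Conditions: 5, 2,4,6-Cl3C6H2COCl, Et3N, PhMe, 23 °C, filter; then 20, PhMe, 50 °C (no DMAP)
Reagents that add atoms: none
Why: Yamaguchi-type mixed-anhydride esterification of the only free secondary hydroxyl (O3 and O5 are silylated); without DMAP or excess base neither angelate isomerisation nor E1cB loss of the β-acyloxy group occurs.

Step 12
Reactants: 21 tris-angelate enone
Product: 22 bis-TES ether of the target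
Conditions: (S)-Me-CBS (0.5 equiv), catecholborane, PhMe, −78 °C; MeOH
Reagents that add atoms: none
Why: Corey–Bakshi–Shibata reduction: the enone carbonyl is reduced 1,2 with the isopropenyl group as the large substituent, giving 10R (8,10-syn), while the ring ketone, flanked by a quaternary and an acyloxy carbon, is too hindered to react.

Step 13
Reactants: 22 bis-TES ether of the target
Product: 23 target CNP0273696.1
Conditions: HF·pyridine, pyridine, THF, 0→23 °C
Reagents that add atoms: none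
Why: Fluoride-mediated cleavage of both triethylsilyl ethers under buffered acidic conditions, where 1,2-/1,3-acyl migration and α-ketol rearrangement do not occur; no stereocentre is touched.

## Compound list

1 | (R)-(−)-carvone, (5R)-2-methyl-5-(prop-1-en-2-yl)cyclohex-2-en-1-one | C=C(C)[C@H]1CC(=O)C(C)=CC1 | starting material
2 | kinetic TMS dienol ether of 1, (5R)-2-methyl-5-(prop-1-en-2-yl)-1-(trimethylsilyloxy)cyclohexa-1(6),2-diene | C=C(C)[C@H]1C=C(O[Si](C)(C)C)C(C)=CC1 | intermediate (not isolated)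
3 | (5S,6S)-2-methyl-5-(prop-1-en-2-yl)-6-(trimethylsilyloxy)cyclohex-2-en-1-one | C=C(C)[C@H]1[C@H](O[Si](C)(C)C)C(=O)C(C)=CC1 | intermediate (not isolated)
4 | trans-6-hydroxycarvone, (5S,6S)-6-hydroxy-2-methyl-5-(prop-1-en-2-yl)cyclohex-2-en-1-one | C=C(C)[C@H]1[C@H](O)C(=O)C(C)=CC1 | intermediate
5 | angelic acid, (Z)-2-methylbut-2-enoic acid | C/C=C(/C)C(=O)O | starting material
6 | trans-6-angeloyloxycarvone, (1S,6S)-3-methyl-2-oxo-6-(prop-1-en-2-yl)cyclohex-3-en-1-yl (Z)-2-methylbut-2-enoate | C=C(C)[C@H]1[C@H](OC(=O)/C(C)=C\C)C(=O)C(C)=CC1 | intermediate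
7 | (1S,2S,6S)-2-hydroxy-3-methyl-6-(prop-1-en-2-yl)cyclohex-3-en-1-yl angelate (target numbering: 5β-OAng, 4α-OH, Δ2, 6α-isopropenyl) | C=C(C)[C@H]1[C@H](OC(=O)/C(C)=C\C)[C@@H](O)C(C)=CC1 | intermediate
8 | 5β-angeloyloxy-2α,3α-epoxy-4α-hydroxy-3β-methyl-6α-(prop-1-en-2-yl)cyclohexane (target numbering) | C=C(C)[C@H]1[C@H](OC(=O)/C(C)=C\C)[C@@H](O)[C@@]2(C)O[C@H]2C1 | intermediate
9 | 5β-angeloyloxy-3α,4α-dihydroxy-3β-methyl-6α-(prop-1-en-2-yl)cyclohexan-2-one (target numbering) | C=C(C)[C@H]1[C@H](OC(=O)/C(C)=C\C)[C@@H](O)[C@@](C)(O)C(=O)C1 | intermediate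
10 | 4α-O-trifluoromethanesulfonate of 9 | C=C(C)[C@H]1[C@H](OC(=O)/C(C)=C\C)[C@@H](OS(=O)(=O)C(F)(F)F)[C@@](C)(O)C(=O)C1 | intermediate (not isolated)
11 | cis-fused (O4β,O5β) 2-[(Z)-but-2-en-2-yl]-1,3-dioxolan-2-ylium triflate of the 3α-hydroxy-2-ketone | C=C(C)[C@H]1[C@@H]2OC(/C(C)=C\C)=[O+][C@@H]2[C@@](C)(O)C(=O)C1.[O-]S(=O)(=O)C(F)(F)F | intermediate (not isolated)
12 | 4β-angeloyloxy-3α,5β-dihydroxy-3β-methyl-6α-(prop-1-en-2-yl)cyclohexan-2-one (target numbering) | C=C(C)[C@H]1[C@H](O)[C@H](OC(=O)/C(C)=C\C)[C@@](C)(O)C(=O)C1 | intermediate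
13 | 4β-angeloyloxy-3β-methyl-6α-(prop-1-en-2-yl)-2,3α,5β-tris(triethylsilyloxy)cyclohex-1-ene (target numbering) | C=C(C)[C@H]1[C@H](O[Si](CC)(CC)CC)[C@H](OC(=O)/C(C)=C\C)[C@@](C)(O[Si](CC)(CC)CC)C(O[Si](CC)(CC)CC)=C1 | intermediate (not isolated)
14 | 1β,4β-bis(angeloyloxy)-3β-methyl-6α-(prop-1-en-2-yl)-3α,5β-bis(triethylsilyloxy)cyclohexan-2-one (target numbering) | C=C(C)[C@H]1[C@H](O[Si](CC)(CC)CC)[C@H](OC(=O)/C(C)=C\C)[C@@](C)(O[Si](CC)(CC)CC)C(=O)[C@@H]1OC(=O)/C(C)=C\C | intermediate
15 | 6α-(3-chloroprop-1-en-2-yl) analogue of 14 | C=C(CCl)[C@H]1[C@H](O[Si](CC)(CC)CC)[C@H](OC(=O)/C(C)=C\C)[C@@](C)(O[Si](CC)(CC)CC)C(=O)[C@@H]1OC(=O)/C(C)=C\C | intermediate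
16 | 6α-(3-oxoprop-1-en-2-yl) analogue of 14 (2-substituted acrolein) | C=C(C=O)[C@H]1[C@H](O[Si](CC)(CC)CC)[C@H](OC(=O)/C(C)=C\C)[C@@](C)(O[Si](CC)(CC)CC)C(=O)[C@@H]1OC(=O)/C(C)=C\C | intermediate
17 | 3-methylbut-3-en-2-one | CC(=O)C(C)=C | starting material
18 | 3-methylbuta-1,3-dien-2-yl bis[(+)-isopinocampheyl]borinate | C=C(C)C(=C)OB([C@H]1C[C@H]2C[C@@H]([C@@H]1C)C2(C)C)[C@H]1C[C@H]2C[C@@H]([C@@H]1C)C2(C)C | intermediate (not isolated)
19 | O8-bis(isopinocampheyl)boryl aldolate of 20 | C=C(C)C(=O)C[C@H](OB([C@H]1C[C@H]2C[C@@H]([C@@H]1C)C2(C)C)[C@H]1C[C@H]2C[C@@H]([C@@H]1C)C2(C)C)C(=C)[C@H]3[C@H](O[Si](CC)(CC)CC)[C@H](OC(=O)/C(C)=C\C)[C@@](C)(O[Si](CC)(CC)CC)C(=O)[C@@H]3OC(=O)/C(C)=C\C | intermediate (not isolated)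
20 | 6α-[(3S)-3-hydroxy-6-methyl-5-oxohepta-1,6-dien-2-yl] analogue of 14 (8S aldol) | C=C(C)C(=O)C[C@H](O)C(=C)[C@H]1[C@H](O[Si](CC)(CC)CC)[C@H](OC(=O)/C(C)=C\C)[C@@](C)(O[Si](CC)(CC)CC)C(=O)[C@@H]1OC(=O)/C(C)=C\C | intermediate
21 | 6α-[(3S)-3-angeloyloxy-6-methyl-5-oxohepta-1,6-dien-2-yl] analogue of 14 | C=C(C)C(=O)C[C@H](OC(=O)/C(C)=C\C)C(=C)[C@H]1[C@H](O[Si](CC)(CC)CC)[C@H](OC(=O)/C(C)=C\C)[C@@](C)(O[Si](CC)(CC)CC)C(=O)[C@@H]1OC(=O)/C(C)=C\C | intermediate
22 | 3α,5β-bis(triethylsilyl) ether of the target, side chain (3S,5R)-3-angeloyloxy-5-hydroxy-6-methylhepta-1,6-dien-2-yl | C=C(C)[C@H](O)C[C@H](OC(=O)/C(C)=C\C)C(=C)[C@H]1[C@H](O[Si](CC)(CC)CC)[C@H](OC(=O)/C(C)=C\C)[C@@](C)(O[Si](CC)(CC)CC)C(=O)[C@@H]1OC(=O)/C(C)=C\C | intermediate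
23 | CNP0273696.1, (1R,3R,4S,5S,6S,8S,10R)-1,4,8-tris(angeloyloxy)-3,5,10-trihydroxybisabola-7(14),11-dien-2-one | C=C(C)[C@H](O)C[C@H](OC(=O)/C(C)=C\C)C(=C)[C@H]1[C@H](O)[C@H](OC(=O)/C(C)=C\C)[C@@](C)(O)C(=O)[C@@H]1OC(=O)/C(C)=C\C | target

## Totals and risk

Total step count: 13. Longest linear sequence: 13 (fully linear from 1; 5 and 17 are bought).

The three steps most likely to fail:

Step 6 (the proposed new step). The triflate sits on a deactivated, neopentyl-type carbon and must reach a ring-flipped or twist conformer before the angelate can participate, so ionisation may be slow or divert. The fallback uses known chemistry only, sets out from 8 and comes back at 12, bypassing steps 5 and 6. Compound 8 is acylated with 1,1′-thiocarbonyldiimidazole to the 4α-O-(imidazol-1-ylcarbonothioyl) derivative F1. Bu3SnH/AIBN then effects the Barton–Motherwell radical epoxide fragmentation (the radical counterpart of the Wharton transposition) and gives the transposed allylic alcohol F2 (2α-OH, Δ3, 5β-OAng). VO(acac)2/t-BuOOH epoxidation directed by the 2α-OH gives the 3α,4α-epoxy alcohol F3, and Dess–Martin oxidation gives the 3α,4α-epoxy 2-ketone F4. Catalytic HClO4 in wet THF then lets the C5 angelate open the epoxide at C4, the β-carbon of the epoxy ketone, in a known acid-promoted neighbouring-ester epoxide opening. This passes through the same dioxolanylium cation, now generated by strain release instead of sulfonate ionisation, and hydrolyses to 12.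

Step 5. BF3 may trigger Meinwald rearrangement or attack at the tertiary epoxide carbon instead of clean oxidative opening at C2. The fallback sets out from 7 and comes back at 9. Hydroxyl-directed Donohoe dihydroxylation (OsO4·TMEDA, CH2Cl2, −78 °C, syn to 4α-OH and selective for the allylic-alcohol alkene) gives the 2α,3α,4α-triol F5. Its less hindered secondary C2 hydroxyl is then oxidised chemoselectively with TEMPO/PhI(OAc)2 (C4–OH is flanked by the quaternary C3 and the acyloxy-bearing C5) to give 9.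

Step 7. The iodine(III) reagent may be consumed by residual amine or attack the isopropenyl group, and the angelate ligand transfer is untested on such a crowded enol silane. The fallback sets out from 12 and comes back at 14. TESOTf/2,6-lutidine gives the 3α,5β-bis(triethylsilyl) ether F6, and TMSOTf/Et3N gives its TMS enol ether F7. Rubottom oxidation with dimethyldioxirane (attack anti to the C6 substituent) and citric acid work-up gives the 1β-hydroxy ketone F8, which is esterified with 5 by the mixed-anhydride protocol of step 2 to give 14.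

Further compounds
F1 | step 6 | 4α-O-(imidazol-1-ylcarbonothioyl) derivative of 8 | C=C(C)[C@H]1[C@H](OC(=O)/C(C)=C\C)[C@@H](OC(=S)n2ccnc2)[C@@]3(C)O[C@H]3C1
F2 | step 6 | 5β-angeloyloxy-2α-hydroxy-3-methyl-6α-(prop-1-en-2-yl)cyclohex-3-ene (target numbering) | C=C(C)[C@H]1[C@H](OC(=O)/C(C)=C\C)C=C(C)[C@@H](O)C1
F3 | step 6 | 5β-angeloyloxy-3α,4α-epoxy-2α-hydroxy-3β-methyl-6α-(prop-1-en-2-yl)cyclohexane (target numbering) | C=C(C)[C@H]1[C@H](OC(=O)/C(C)=C\C)[C@H]2O[C@@]2(C)[C@@H](O)C1
F4 | step 6 | 5β-angeloyloxy-3α,4α-epoxy-3β-methyl-6α-(prop-1-en-2-yl)cyclohexan-2-one (target numbering) | C=C(C)[C@H]1[C@H](OC(=O)/C(C)=C\C)[C@H]2O[C@@]2(C)C(=O)C1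
F5 | step 5 | 5β-angeloyloxy-2α,3α,4α-trihydroxy-3β-methyl-6α-(prop-1-en-2-yl)cyclohexane (target numbering) | C=C(C)[C@H]1[C@H](OC(=O)/C(C)=C\C)[C@@H](O)[C@@](C)(O)[C@@H](O)C1
F6 | step 7 | 3α,5β-bis(triethylsilyl) ether of 12 | C=C(C)[C@H]1[C@H](O[Si](CC)(CC)CC)[C@H](OC(=O)/C(C)=C\C)[C@@](C)(O[Si](CC)(CC)CC)C(=O)C1
F7 | step 7 | 2-(trimethylsilyloxy)cyclohex-1-ene (TMS enol ether) of F6 | C=C(C)[C@H]1[C@H](O[Si](CC)(CC)CC)[C@H](OC(=O)/C(C)=C\C)[C@@](C)(O[Si](CC)(CC)CC)C(O[Si](C)(C)C)=C1
F8 | step 7 | 1β-hydroxy derivative of F6 | C=C(C)[C@H]1[C@H](O[Si](CC)(CC)CC)[C@H](OC(=O)/C(C)=C\C)[C@@](C)(O[Si](CC)(CC)CC)C(=O)[C@@H]1O
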